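**Retrosynthetic overview**
- The strategy rests on the acyclic ester terminus C1(=O)–C2H2–C3H2 of the pentacosanoyl chain. The only ring, the para-disubstituted benzene ring of tyrosol, is bought intact, so no ring is formed at any stage.
- The saturated C2–C3 unit and the free phenol are traced back through an O-benzyl (E)-2-enoate, a β-mesylate and a β-hydroxy ester to an O-benzyl 3-oxopentacosanoate (reduce, dehydrate, reduce, as in fatty acid biosynthesis).
- Key disconnection: the C2–C3 bond of the β-keto ester is cut into tricosanoyl imidazolide (C3–C25) and a malonic half ester that already carries the O-benzyl tyrosol ester (C1–C2).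
- The half ester comes from tyrosol by phenol benzylation and ring opening of Meldrum's acid; the imidazolide comes from tricosanoic acid and carbonyldiimidazole.

Key step: step 4

Remark: the C3 carbinol centre made in step 5 is formed as a racemate on purpose and is erased in step 7; the target has no stereocentre, so no stereocontrol is needed.

**Route**

Step 1
Reactants: 1 tyrosol; 2 benzyl bromide
Product: 3 2-[4-(benzyloxy)phenyl]ethanol
Conditions: K2CO3, acetone, reflux
Reagents that add atoms: none
Why: Williamson etherification in which carbonate deprotonates only the phenol (far more acidic than the primary alcohol), so benzylation should occur on the phenolic oxygen alone.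

Step 2
Reactants: 3 2-[4-(benzyloxy)phenyl]ethanol; 4 Meldrum's acid
Product: 5 3-{2-[4-(benzyloxy)phenyl]ethoxy}-3-oxopropanoic acid
Conditions: toluene, reflux; NaHCO3 extraction, then acidification
Reagents that add atoms: none
Why: Alcoholysis of the cyclic acylal of Meldrum's acid by a primary alcohol with loss of acetone is a standard route to malonic half esters, and the acid product is separated from neutral material by bicarbonate extraction.

Step 3
Reactants: 6 tricosanoic acid
Product: 7 1-(1H-imidazol-1-yl)tricosan-1-one (tricosanoyl imidazolide)
Conditions: CDI (1.05 equiv), THF, 45 °C, until CO2 evolution ends; used as the warm THF solution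
Reagents that add atoms: 1,1'-carbonyldiimidazole, O=C(n1ccnc1)n1ccnc1
Why: Carboxylic acid activation with carbonyldiimidazole proceeds through the mixed anhydride, which collapses with loss of CO2 to the N-acylimidazole, and the saturated chain carries no other reactive group.

Step 4
Reactants: 5 3-{2-[4-(benzyloxy)phenyl]ethoxy}-3-oxopropanoic acid; 7 1-(1H-imidazol-1-yl)tricosan-1-one
Product: 9 2-[4-(benzyloxy)phenyl]ethyl 3-oxopentacosanoate, via magnesium-chelated acylmalonate half ester 8 (not isolated)
Conditions: 5 (1.5 equiv), MgCl2, Et3N, THF/MeCN, rt; then 7 in THF, rt → 45 °C; 1 M HCl work-up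
Reagents that add atoms: none
Why: MgCl2 and Et3N convert half ester 5 into its magnesium-chelated carboxylate enolate, whose central carbon (future C2) attacks the carbonyl of imidazolide 7 (future C3) and expels imidazole to give the chelated acylmalonate 8. Loss of CO2 from 8, completed on acidification, leaves β-keto ester 9 and makes the C2–C3 bond formation irreversible. The closest known reaction type is the decarboxylative Claisen condensation of magnesium malonate half esters with acyl imidazolides, the laboratory counterpart of the ketosynthase step of fatty acid biosynthesis. No ring is closed and no stereocentre is formed. The step needs C- over O-acylation and mono- over double acylation; the bidentate magnesium chelate ties up both malonate oxygens and leaves carbon as the nucleophilic site, and after decarboxylation the product rests as a stabilised magnesium β-keto ester enolate that the mild imidazolide does not acylate again. The benzyl ether, the arylethyl ester and the saturated chain are inert to these nearly neutral conditions, and the excess of 5 makes up for enolate lost by proton transfer to the product.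

Step 5
Reactants: 9 2-[4-(benzyloxy)phenyl]ethyl 3-oxopentacosanoate
Product: 10 2-[4-(benzyloxy)phenyl]ethyl (±)-3-hydroxypentacosanoate
Conditions: NaBH4, THF/EtOH, −10 → 0 °C; aqueous NH4Cl quench
Reagents that add atoms: none
Why: Borohydride reduction of the ketone of a β-keto ester is much faster than attack on the ester at low temperature, and the new C3 carbinol centre forms as a racemate, which does not matter because C3 becomes a methylene later.

Step 6
Reactants: 10 2-[4-(benzyloxy)phenyl]ethyl (±)-3-hydroxypentacosanoate
Product: 11 2-[4-(benzyloxy)phenyl]ethyl (±)-3-(methylsulfonyloxy)pentacosanoate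
Conditions: MsCl, Et3N, CH2Cl2, 0 °C
Reagents that add atoms: methanesulfonyl chloride, CS(=O)(=O)Cl
Why: Sulfonylation of a secondary alcohol with methanesulfonyl chloride and triethylamine is general, and any elimination that starts early only gives the product of the next step.

Step 7
Reactants: 11 2-[4-(benzyloxy)phenyl]ethyl (±)-3-(methylsulfonyloxy)pentacosanoate
Product: 12 2-[4-(benzyloxy)phenyl]ethyl (E)-pentacos-2-enoate
Conditions: DBU, THF, 0 °C → rt
Reagents that add atoms: none
Why: E1cB elimination, in which DBU removes the acidic α-proton and the ester enolate expels mesylate, should give the conjugated (E)-enoate, and any alkene isomer converges to the same product in step 8.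

Step 8
Reactants: 12 2-[4-(benzyloxy)phenyl]ethyl (E)-pentacos-2-enoate
Product: 13 2-(4-hydroxyphenyl)ethyl pentacosanoate
Conditions: H2 (1 atm), 10% Pd/C, EtOAc/THF, 40 °C
Reagents that add atoms: none
Why: Heterogeneous catalytic hydrogenation saturates the C2–C3 alkene and hydrogenolyses the benzylic C–O bond of the aryl benzyl ether in one operation, while the homobenzylic C–O bond of the 2-arylethyl ester and the phenol ring are not cleaved or reduced.

**Compound list**
1 | tyrosol, 4-(2-hydroxyethyl)phenol | OCCc1ccc(O)cc1 | starting material
2 | benzyl bromide | BrCc1ccccc1 | starting material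
3 | 2-[4-(benzyloxy)phenyl]ethanol | OCCc1ccc(OCc2ccccc2)cc1 | intermediate
4 | Meldrum's acid, 2,2-dimethyl-1,3-dioxane-4,6-dione | CC1(C)OC(=O)CC(=O)O1 | starting material
5 | 3-{2-[4-(benzyloxy)phenyl]ethoxy}-3-oxopropanoic acid | OC(=O)CC(=O)OCCc1ccc(OCc2ccccc2)cc1 | intermediate
6 | tricosanoic acid | CCCCCCCCCCCCCCCCCCCCCCC(=O)O | starting material
7 | 1-(1H-imidazol-1-yl)tricosan-1-one | CCCCCCCCCCCCCCCCCCCCCCC(=O)n1ccnc1 | intermediate
8 | 2-({2-[4-(benzyloxy)phenyl]ethoxy}carbonyl)-3-oxopentacosanoic acid, present as its magnesium chelate | CCCCCCCCCCCCCCCCCCCCCCC(=O)C(C(=O)O)C(=O)OCCc1ccc(OCc2ccccc2)cc1 | intermediate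
9 | 2-[4-(benzyloxy)phenyl]ethyl 3-oxopentacosanoate | CCCCCCCCCCCCCCCCCCCCCCC(=O)CC(=O)OCCc1ccc(OCc2ccccc2)cc1 | intermediate
10 | 2-[4-(benzyloxy)phenyl]ethyl (±)-3-hydroxypentacosanoate (racemic at C3) | CCCCCCCCCCCCCCCCCCCCCCC(O)CC(=O)OCCc1ccc(OCc2ccccc2)cc1 | intermediate
11 | 2-[4-(benzyloxy)phenyl]ethyl (±)-3-(methylsulfonyloxy)pentacosanoate (racemic at C3) | CCCCCCCCCCCCCCCCCCCCCCC(OS(C)(=O)=O)CC(=O)OCCc1ccc(OCc2ccccc2)cc1 | intermediate
12 | 2-[4-(benzyloxy)phenyl]ethyl (E)-pentacos-2-enoate | CCCCCCCCCCCCCCCCCCCCCC/C=C/C(=O)OCCc1ccc(OCc2ccccc2)cc1 | intermediate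
13 | 2-(4-hydroxyphenyl)ethyl pentacosanoate | CCCCCCCCCCCCCCCCCCCCCCCCC(=O)OCCc1ccc(O)cc1 | target

**Step count**
Total steps: 8. Longest linear sequence: 7 (steps 1, 2, 4, 5, 6, 7, 8); step 3 is the one-step side branch.

**Steps most likely to fail**

1. Step 4. The malonate enolate may be quenched by proton transfer from the forming β-keto ester, or acylated on oxygen, so that the sparingly soluble long-chain imidazolide is consumed incompletely and hydrolysed at work-up. Fallback, setting out from 6 (with 4 and 3) and returning at 9: tricosanoic acid 6 would be condensed with Meldrum's acid 4 (DCC, DMAP, CH2Cl2, 0 °C → rt) to give the acyl Meldrum's acid 5-(1-hydroxytricosylidene)-2,2-dimethyl-1,3-dioxane-4,6-dione F1. Heating F1 with alcohol 3 in toluene at reflux would open the dioxanedione through the acylketene, with loss of acetone and CO2, and give β-keto ester 9 directly.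

2. Step 5. Over-reduction of the β-hydroxy ester to the 1,3-diol, or alkoxide-mediated exchange of the arylethyl ester with the alcohol cosolvent, would cut the ester linkage that the route carries through. Fallback, setting out from 9 and returning at 12 (steps 5 to 7 are bypassed): β-keto ester 9 would be converted with Tf2O and aqueous LiOH in toluene at 5 °C into the enol triflate 2-[4-(benzyloxy)phenyl]ethyl (Z)-3-{[(trifluoromethyl)sulfonyl]oxy}pentacos-2-enoate F2. The C–O bond of F2 would then be reduced with formate under homogeneous palladium catalysis (Pd(OAc)2, PPh3, HCO2H, Bu3N, DMF, 60 °C), with retention of alkene geometry, to give enoate 12; the benzyl ether is not touched by this soluble catalyst.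

3. Step 8. The benzyl ether hydrogenolysis may stall after the alkene is saturated, because the waxy saturated ester deposits on the catalyst or because sulfur traces from the mesylate chemistry poison it. Fallback, setting out from 12 and returning at 13: the alkene alone would be hydrogenated homogeneously (H2, RhCl(PPh3)3, toluene/EtOH, 40 °C) to give 2-[4-(benzyloxy)phenyl]ethyl pentacosanoate F3. The aryl benzyl ether of F3 would then be cleaved by a Lewis acid with a cation scavenger (BCl3, pentamethylbenzene, CH2Cl2, −78 °C), conditions that leave the ester intact, to give target 13.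

**Further compounds**
F1 | step 4 | 5-(1-hydroxytricosylidene)-2,2-dimethyl-1,3-dioxane-4,6-dione | CCCCCCCCCCCCCCCCCCCCCCC(O)=C1C(=O)OC(C)(C)OC1=O
F2 | step 5 | 2-[4-(benzyloxy)phenyl]ethyl (Z)-3-{[(trifluoromethyl)sulfonyl]oxy}pentacos-2-enoate | CCCCCCCCCCCCCCCCCCCCCC/C(OS(=O)(=O)C(F)(F)F)=C/C(=O)OCCc1ccc(OCc2ccccc2)cc1
F3 | step 8 | 2-[4-(benzyloxy)phenyl]ethyl pentacosanoate | CCCCCCCCCCCCCCCCCCCCCCCCC(=O)OCCc1ccc(OCc2ccccc2)cc1
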